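If you want a quick number for cedar, maple and larch, I would reckon the fall of substrate once and treat the scavenger as a small correction to it.

in all of them: substrate 0.25 M; reagent 0.325 M
- alpha: scavenger 0.14 M; run made earlier
- epsilon: scavenger 0.67 M; run made earlier
- cedar: scavenger 0.120 M; time 6.0 h
- maple: scavenger 0.250 M; time 6.0 h
- larch: scavenger 0.500 M; time 6.0 h

| run | time / h | substrate / % | bis adduct / % |
|---|---|---|---|
| alpha | 0.500 | 97.0 | 0 |
| alpha | 1.33 | 89.4 | 0.7 |
| alpha | 2.50 | 82.8 | 0 |
| alpha | 4.00 | 75.3 | 0 |
| epsilon | 0.500 | 97.3 | 0 |
| epsilon | 1.33 | 92.2 | 0 |
| epsilon | 2.50 | 84.5 | 0.8 |
| epsilon | 4.00 | 78.0 | 0 |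

(scatter of a reading: 1 percentage point)

- the earlier runs were read with a standard deviation of 1 percentage point
- what has gone from substrate into another species counts as reacted, even if it can come back

* part of the substrate that has reacted at the end, cedar
* part of the substrate that has reacted at the end, maple
* part of the substrate that has reacted at the end, larch
* what raising the concentration of scavenger from its lowest to its highest value here does to the part of the substrate that has reacted (changes below 5 percentage points count as none) (it falls / no change / it rises)

1. Alpha has 75.3% of its substrate charge left after 4.00 h, so for the large term I take a first-order constant of 0.0709 h⁻¹, which carried to 6.0 h puts the reacted fraction of cedar at 34.7%.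

2. For the small term I leave out the earliest reading and average, over the other 3, how much more of its charge epsilon keeps as substrate than alpha does, which gives 2.4 percentage points, the scavenger gap; it is a reading, and each substrate reading behind it has a standard deviation of 1 point.

3. I read the gap as a fixed offset in the reacted fraction, so I commit to 34.7% for cedar, 33.5% for maple, midway, and 32.3% for larch, and since the gap stays under the 5 points that counts as a change, I expect no change.

4. The forecast, reached by its own fit and interpolation, says 34.5%, 33.5% and 32%, with the trend no change, on the ground that “Fivefold more scavenger therefore has at most a slight slowing effect”; my cedar figure stands 0.20 points above it.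

    substrate + reagent → first product + released group (k = 0.200 L mol⁻¹ h⁻¹)
    scavenger + released group → scavenged by-product (k = 28.0 L mol⁻¹ h⁻¹)
    reagent + first product → bis adduct + released group (k = 0.00490 L mol⁻¹ h⁻¹)
    substrate + released group ⇌ idle adduct, settled at all times (K = 10.0 L mol⁻¹)

The flask gives 31.5% for cedar, 29.9% for maple and 29.3% for larch, so the trend is no change, with a change of −2.2 points. At the end cedar holds 3.37% of its substrate charge as idle adduct and larch 0.542%. Taking the scavenger gap from cedar gives 29.1% beside the 29.3% of larch, and the same subtraction on the two flasks left for 60.0 h, where cedar has reacted 88.7%, gives 86.3% beside the 85.9% of larch.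

Readings and results stem from a simulated flask from invented constants; noise was put on by code.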